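The central oxazole carries hydrogen at C4, indole C3 at C5 and pyrrole C2 at C2. That C4–H, C5-aryl pattern is what an aldehyde and TosMIC deliver, so the ring is cut at C4–C5 and O1–C2. In one operation the formyl carbon on indole C3 becomes oxazole C5 and its oxygen becomes O1. The heterocycle grows on the carbon crowded by the 4-OMe group, and no cross-coupling is needed there. The precursor is 6-bromo-4-methoxyindole-3-carbaldehyde blocked at N1 by SEM, two steps from the commercial indole. The acidic oxazole C2–H then allows iodination, iodide-selective Suzuki coupling, pyrrole bromination and deprotection.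

Key step: step 3

Remark: the target has no stereocentre; the two stereocentres of the transient oxazoline 7 (drawn trans, racemic) disappear in the same flask, and 1, 6 and 11 are taken as catalogue compounds.

Step 1
Reactants: 1 6-bromo-4-methoxy-1H-indole
Product: 3 6-bromo-4-methoxy-1H-indole-3-carbaldehyde, via indolylmethylidene iminium salt 2 (not isolated)
Conditions: POCl3, DMF, 0 °C to 40 °C; then aq. NaOH
Reagents that add atoms: N,N-dimethylformamide, CN(C)C=O; water, O
Why: Vilsmeier–Haack formylation: the chloroiminium ion formed from POCl3 and DMF is attacked by the enamine-like C3, the most nucleophilic carbon of the indole, and aqueous base hydrolyses iminium salt 2 to the aldehyde while C6–Br and the methyl ether stay untouched.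

Step 2
Reactants: 3 6-bromo-4-methoxy-1H-indole-3-carbaldehyde
Product: 5 6-bromo-4-methoxy-1-(2-trimethylsilylethoxymethyl)indole-3-carbaldehyde, via sodium indolide 4 (not isolated)
Conditions: NaH, THF, 0 °C; then SEMCl, 0 °C to rt
Reagents that add atoms: 2-(trimethylsilyl)ethoxymethyl chloride, C[Si](C)(C)CCOCCl
Why: N-alkylation of an indolide by a chloromethyl ether (SN2 type): the 3-formyl group makes N1–H acidic enough for clean deprotonation, alkylation at nitrogen keeps the indole aromatic, and formylating before protecting spares the acid-sensitive SEM group any contact with POCl3.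

Step 3
Reactants: 5 6-bromo-4-methoxy-1-(2-trimethylsilylethoxymethyl)indole-3-carbaldehyde; 6 tosylmethyl isocyanide
Product: 8 5-[6-bromo-4-methoxy-1-(2-trimethylsilylethoxymethyl)indol-3-yl]oxazole, via trans-4-tosyl-4,5-dihydrooxazole 7 (not isolated)
Conditions: K2CO3, MeOH, reflux
Reagents that add atoms: none
Why: K2CO3 deprotonates the methylene of 6, which is acidified by the sulfonyl and isocyano groups, and the carbanion adds to the formyl carbon of 5 to form C4–C5. The alkoxide so formed attacks the terminal isocyanide carbon to form O1–C2, a 5-endo-dig closure that is normal for isocyanides, and protonation at C2 gives oxazoline 7. Base then removes the C5 proton with loss of p-toluenesulfinate from C4, and the aromaticity gained drives the whole sequence forward; this is the Van Leusen oxazole synthesis, well established for aryl and heteroaryl aldehydes. The two stereocentres of 7 (C4 and C5, trans for steric reasons) vanish in the elimination, so nothing has to control them. The step needs only chemoselectivity: SEM replaces the N1–H whose deprotonation by carbonate would convert the aldehyde into an unreactive vinylogous amidate, and C6–Br, the methyl ether and the SEM acetal are inert to K2CO3 in methanol. Regiochemistry is built in, because the aldehyde carbon can only become C5 and the TosMIC methylene can only become the unsubstituted C4.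

Step 4
Reactants: 8 5-[6-bromo-4-methoxy-1-(2-trimethylsilylethoxymethyl)indol-3-yl]oxazole
Product: 10 5-[6-bromo-4-methoxy-1-(2-trimethylsilylethoxymethyl)indol-3-yl]-2-iodooxazole, via 2-lithiooxazole 9 (not isolated)
Conditions: LiN(SiMe3)2, THF, −78 °C; then I2, −78 °C
Reagents that add atoms: iodine, [I][I]
Why: Deprotonation and electrophilic iodination of an oxazole at C2: the C2–H between O1 and N3 is the only proton within reach of LiN(SiMe3)2, this amide base cannot exchange the C6 bromine as an alkyllithium would, and quenching in THF without a polar cosolvent places iodine at C2 and not at C4.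

Step 5
Reactants: 10 5-[6-bromo-4-methoxy-1-(2-trimethylsilylethoxymethyl)indol-3-yl]-2-iodooxazole; 11 1-Boc-pyrrole-2-boronic acid
Product: 12 tert-butyl 2-{5-[6-bromo-4-methoxy-1-(2-trimethylsilylethoxymethyl)indol-3-yl]oxazol-2-yl}pyrrole-1-carboxylate
Conditions: 11 (1.5 equiv), Pd(PPh3)4 (5 mol %), Na2CO3, DME–H2O, 60 °C
Reagents that add atoms: none
Why: Suzuki–Miyaura coupling: zerovalent palladium inserts into the weak carbon–iodine bond at the electron-poor oxazole C2 much faster than into the carbon–bromine bond of the electron-rich indole, so a triphenylphosphine catalyst at moderate temperature should couple only at C2 and leave C6–Br and the Boc group in place.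

Step 6
Reactants: 12 tert-butyl 2-{5-[6-bromo-4-methoxy-1-(2-trimethylsilylethoxymethyl)indol-3-yl]oxazol-2-yl}pyrrole-1-carboxylate
Product: 13 tert-butyl 2-bromo-5-{5-[6-bromo-4-methoxy-1-(2-trimethylsilylethoxymethyl)indol-3-yl]oxazol-2-yl}pyrrole-1-carboxylate
Conditions: NBS (1.0 equiv), THF, −78 °C to 0 °C, dark
Reagents that add atoms: N-bromosuccinimide, O=C1CCC(=O)N1Br
Why: Electrophilic aromatic bromination: N-Boc-pyrroles take up one equivalent of N-bromosuccinimide in cold THF at a free α-carbon, which here is only C5, whereas indole C2 (hemmed in by SEM and the oxazole), oxazole C4 and the bromine-bearing benzenoid ring should react more slowly.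

Step 7
Reactants: 13 tert-butyl 2-bromo-5-{5-[6-bromo-4-methoxy-1-(2-trimethylsilylethoxymethyl)indol-3-yl]oxazol-2-yl}pyrrole-1-carboxylate
Product: 15 6-bromo-3-[2-(5-bromo-1H-pyrrol-2-yl)oxazol-5-yl]-4-methoxy-1H-indole, via N-SEM bromopyrrole 14 (not isolated)
Conditions: NaOMe (cat.), MeOH–THF, rt; evaporate; then Bu4NF, H2NCH2CH2NH2, THF, 65 °C
Reagents that add atoms: none
Why: Two standard N-deprotections in sequence: methoxide transfers the activated pyrrole carbamate to methanol (acyl transfer), then fluoride attacks silicon and the SEM group fragments by β-elimination while ethylenediamine binds the formaldehyde released, and the wholly non-acidic medium spares the bromopyrrole and both carbon–bromine bonds.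

Compound list
1 | 6-bromo-4-methoxy-1H-indole | COc1cc(Br)cc2[nH]ccc12 | starting material
2 | [(6-bromo-4-methoxy-1H-indol-3-yl)methylidene]dimethylammonium dichlorophosphate | COc1cc(Br)cc2[nH]cc(C=[N+](C)C)c12.[O-]P(=O)(Cl)Cl | intermediate
3 | 6-bromo-4-methoxy-1H-indole-3-carbaldehyde | COc1cc(Br)cc2[nH]cc(C=O)c12 | intermediate
4 | sodium 6-bromo-3-formyl-4-methoxyindol-1-ide | COc1cc(Br)cc2[n-]cc(C=O)c12.[Na+] | intermediate
5 | 6-bromo-4-methoxy-1-(2-trimethylsilylethoxymethyl)indole-3-carbaldehyde | COc1cc(Br)cc2c1c(C=O)cn2COCC[Si](C)(C)C | intermediate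
6 | tosylmethyl isocyanide (TosMIC) | Cc1ccc(S(=O)(=O)C[N+]#[C-])cc1 | starting material
7 | trans-5-[6-bromo-4-methoxy-1-(2-trimethylsilylethoxymethyl)indol-3-yl]-4-tosyl-4,5-dihydrooxazole (racemic, the 4S,5S enantiomer drawn) | COc1cc(Br)cc2c1c([C@@H]3OC=N[C@H]3S(=O)(=O)c4ccc(C)cc4)cn2COCC[Si](C)(C)C | intermediate
8 | 5-[6-bromo-4-methoxy-1-(2-trimethylsilylethoxymethyl)indol-3-yl]oxazole | COc1cc(Br)cc2c1c(-c3cnco3)cn2COCC[Si](C)(C)C | intermediate
9 | 5-[6-bromo-4-methoxy-1-(2-trimethylsilylethoxymethyl)indol-3-yl]-2-lithiooxazole | COc1cc(Br)cc2c1c(-c3cnc([Li])o3)cn2COCC[Si](C)(C)C | intermediate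
10 | 5-[6-bromo-4-methoxy-1-(2-trimethylsilylethoxymethyl)indol-3-yl]-2-iodooxazole | Ic1ncc(-c2cn(COCC[Si](C)(C)C)c3cc(Br)cc(OC)c23)o1 | intermediate
11 | 1-Boc-pyrrole-2-boronic acid | CC(C)(C)OC(=O)n1cccc1B(O)O | starting material
12 | tert-butyl 2-{5-[6-bromo-4-methoxy-1-(2-trimethylsilylethoxymethyl)indol-3-yl]oxazol-2-yl}pyrrole-1-carboxylate | COc1cc(Br)cc2c1c(-c3cnc(-c4cccn4C(=O)OC(C)(C)C)o3)cn2COCC[Si](C)(C)C | intermediate
13 | tert-butyl 2-bromo-5-{5-[6-bromo-4-methoxy-1-(2-trimethylsilylethoxymethyl)indol-3-yl]oxazol-2-yl}pyrrole-1-carboxylate | COc1cc(Br)cc2c1c(-c3cnc(-c4ccc(Br)n4C(=O)OC(C)(C)C)o3)cn2COCC[Si](C)(C)C | intermediate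
14 | 2-(5-bromo-1H-pyrrol-2-yl)-5-[6-bromo-4-methoxy-1-(2-trimethylsilylethoxymethyl)indol-3-yl]oxazole | COc1cc(Br)cc2c1c(-c3cnc(-c4ccc(Br)[nH]4)o3)cn2COCC[Si](C)(C)C | intermediate
15 | 6-bromo-3-[2-(5-bromo-1H-pyrrol-2-yl)oxazol-5-yl]-4-methoxy-1H-indole (CNP0145233.0) | COc1cc(Br)cc2[nH]cc(-c3cnc(-c4ccc(Br)[nH]4)o3)c12 | target

Total step count: 7. Longest linear sequence: 7 steps, from 1 to 15 (6 and 11 are bought).

Steps most likely to fail

Step 6. The bromination may lose site selectivity, with competing attack on the indole or oxazole ring or a second bromination of the pyrrole. The cause would be that the carbamate and the oxazole together damp the pyrrole. The fallback swaps bromination and Boc removal; it sets out from 12 and comes back to the route at 14.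
- The carbamate is taken off first (NaOMe cat., MeOH–THF, rt) to give 5-[6-bromo-4-methoxy-1-(2-trimethylsilylethoxymethyl)indol-3-yl]-2-(1H-pyrrol-2-yl)oxazole F1.
- The free N–H pyrrole of this compound is by far the most nucleophilic ring present. One equivalent of N-bromosuccinimide in THF or acetone at −78 °C should therefore be consumed at its open α-carbon C5.
- This gives 14, now isolated, which needs only the fluoride stage of step 7.

Step 5. Four processes could erode the coupling: protodeboronation of the pyrrolylboronic acid, hydrolytic loss of its carbamate in the aqueous base, decay of the sensitive iodooxazole before it couples, and insertion of palladium at C6–Br. The fallback reverses the polarity of the coupling (Negishi reaction). It sets out from 8, comes back at 12 and makes step 4 unnecessary.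
- Compound 8 is deprotonated as in step 4 to 9 and transmetalated with ZnCl2 to the ring-closed {5-[6-bromo-4-methoxy-1-(2-trimethylsilylethoxymethyl)indol-3-yl]oxazol-2-yl}zinc chloride F2.
- The partner comes from tert-butyl pyrrole-1-carboxylate. Carbamate-directed α-lithiation with lithium 2,2,6,6-tetramethylpiperidide (THF, −78 °C) gives tert-butyl 2-lithiopyrrole-1-carboxylate F3, and an iodine quench gives tert-butyl 2-iodopyrrole-1-carboxylate F4.
- F2 and F4 are joined with Pd(PPh3)4 in THF at 50 °C. The medium is anhydrous and free of added base, and the only carbon–iodine bond sits on the pyrrole partner.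

Step 3. Addition may be slow, because the carbonyl is still a vinylogous formamide and is crowded by the peri 4-OMe group. Base-induced decay of the isocyanide, or stalling before sulfinate loss, could then overtake the annulation. The fallback attaches a preformed oxazole by cross-coupling; it sets out from 1 and comes back at 8.
- Iodination at C3 (N-iodosuccinimide, DMF, 0 °C) gives 6-bromo-3-iodo-4-methoxy-1H-indole F5.
- NaH in THF converts F5 into sodium 6-bromo-3-iodo-4-methoxyindol-1-ide F6, and SEMCl then gives 6-bromo-3-iodo-4-methoxy-1-(2-trimethylsilylethoxymethyl)indole F7.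
- An iodide-selective Suzuki–Miyaura coupling with commercial 2-(triisopropylsilyl)oxazole-5-boronic acid pinacol ester (Pd(dppf)Cl2, K3PO4, dioxane–H2O, 70 °C) gives 5-[6-bromo-4-methoxy-1-(2-trimethylsilylethoxymethyl)indol-3-yl]-2-(triisopropylsilyl)oxazole F8.
- Bu4NF in THF at 0 °C removes the labile C2 silyl group, leaves SEM in place and delivers 8.

Further compounds
F1 | step 6 | 5-[6-bromo-4-methoxy-1-(2-trimethylsilylethoxymethyl)indol-3-yl]-2-(1H-pyrrol-2-yl)oxazole | COc1cc(Br)cc2c1c(-c3cnc(-c4ccc[nH]4)o3)cn2COCC[Si](C)(C)C
F2 | step 5 | {5-[6-bromo-4-methoxy-1-(2-trimethylsilylethoxymethyl)indol-3-yl]oxazol-2-yl}zinc chloride | COc1cc(Br)cc2c1c(-c3cnc([Zn]Cl)o3)cn2COCC[Si](C)(C)C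
F3 | step 5 | tert-butyl 2-lithiopyrrole-1-carboxylate | CC(C)(C)OC(=O)n1cccc1[Li]
F4 | step 5 | tert-butyl 2-iodopyrrole-1-carboxylate | CC(C)(C)OC(=O)n1cccc1I
F5 | step 3 | 6-bromo-3-iodo-4-methoxy-1H-indole | Ic1c[nH]c2cc(Br)cc(OC)c12
F6 | step 3 | sodium 6-bromo-3-iodo-4-methoxyindol-1-ide | Ic1c[n-]c2cc(Br)cc(OC)c12.[Na+]
F7 | step 3 | 6-bromo-3-iodo-4-methoxy-1-(2-trimethylsilylethoxymethyl)indole | Ic1cn(COCC[Si](C)(C)C)c2cc(Br)cc(OC)c12
F8 | step 3 | 5-[6-bromo-4-methoxy-1-(2-trimethylsilylethoxymethyl)indol-3-yl]-2-(triisopropylsilyl)oxazole | CC(C)[Si](C(C)C)(C(C)C)c1ncc(-c2cn(COCC[Si](C)(C)C)c3cc(Br)cc(OC)c23)o1
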